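(The readings were generated by integration with constants of no real substance; the scatter is artificial.)

The ratio of reagent to solid substrate is what I have to set for the next flask, and with little solid I would rather pay in reagent. The choice is 2.00 equivalents for 10 min, or more.

| flask | solid substrate | reagent | remark | time |
|---|---|---|---|---|
| autumn | 0.20 M | 0.20 M | run made earlier |  |
| dusk | 0.20 M | 0.80 M | run made earlier |  |
| midnight | 0.10 M | 0.40 M | run made earlier |  |
| flask | 0.20 M | 0.400 M |  | 10 min |

| run | time / min | target / % | solid product / % |
|---|---|---|---|
| autumn | 3.00 | 54.7 | 52.6 |
| autumn | 6.00 | 60.4 | 57.1 |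
| autumn | 10.0 | 61.0 | 57.4 |
| autumn | 12.0 | 61.1 | 58.9 |
| dusk | 1.00 | 79.9 | 75.9 |
| dusk | 2.00 | 91.3 | 87.5 |
| dusk | 5.00 | 97.1 | 93.5 |
| dusk | 12.0 | 98.6 | 95.3 |
| midnight | 1.50 | 82.8 | 77.2 |
| midnight | 4.00 | 93.8 | 89.3 |
| midnight | 8.00 | 96.9 | 91.0 |
| midnight | 12.0 | 97.7 | 93.5 |

(scatter of a reading: 0.5 percentage points)

- what is said of target includes solid product
- solid substrate, solid product is a solid; its amount is given per volume of the solution
- the analysis behind the earlier runs scatters by 0.5 percentage points, standard deviation
- at the start none of the solid substrate is in solution
- dissolved substrate means what is dissolved; the solid is not counted in it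

* how much target and solid product together there is at 10 min, in percent of the solid substrate charged
* concentration of dissolved substrate in solution at 10 min, in percent of saturation

I count one reagent per target. In the autumn run I read 0.637 for the waste ratio, the reagent charged that does not end in target per target made. At 4.00 equivalents the dusk run reads 3.06 and the midnight run 3.09, so these two runs, at different concentrations, read close together, and the midnight reading is higher than the autumn one. My flask lies midway between these ends on a logarithmic scale of equivalents, so I join them by the geometric mean, 1.40. That gives 83.2% target, solid product counted in it, as my estimate for the flask. The substrate not turned into target is then 0.0336 M. Taking the same remainder of the autumn run, 0.0778 M, as a stand-in for saturation, and supposing the remainder of the flask dissolved, I estimate 43.2% of saturation.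

The forecast says 90% (84% to 95%) of target and solid product, above my estimate, and 92% (75% to 99%) of saturation, also above mine: “the solution should be close to saturation”.

The flask gives 87.8% of target and solid product and 25.1% of saturation, with solid substrate at 0% and dissolved substrate at 12.2% of the charge.

    solid substrate ⇌ dissolved substrate, rate k1*(cs1 - [dissolved substrate]) while solid is left; crystals form when [dissolved substrate] > cs1 (solubility = 0.0970 M, k = 0.410 s⁻¹)
    dissolved substrate + reagent → target (k = 0.110 M⁻¹ s⁻¹)
    reagent → side product (k = 0.00180 s⁻¹)
    solid product ⇌ target, rate k4*(cs4 - [target]) while solid is left; crystals form when [target] > cs4 (solubility = 5.20 mM, k = 0.690 s⁻¹)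
    2 reagent → self-condensation product (k = 0.0250 M⁻¹ s⁻¹)
    reagent → decomposition product (k = 6.50 × 10⁻⁵ s⁻¹)

The waste ratio of the flask at 10 min is 1.28. The main reason for the shortfall is self-condensation: the run without that step gives >99.9% against 87.8%. The 0.0886 M of self-condensation product in the flask holds 0.177 M of reagent, out of 0.224 M that did not end in target.

With 0.34 M of solid substrate, 1.18 equiv, the same join gives a waste ratio of 0.766 and so 66.6%. That neighbour flask gives 56.7%, a waste ratio of 1.07, with reagent the limiting reagent at 0.022% of its charge left.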